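The tridepside is opened at the ester linking ring A (dimethoxy end ring) to middle ring B and, at the same time, at the A-C1–carbonyl bond, so that the shielded acyl carbon arrives as carbon monoxide. A single palladium-catalysed carbonylative esterification unites an aryl triflate, CO and the unchelated B-C4 phenol of benzyl lecanorate, creating one C–C and one C–O bond. The feature exploited is the para relationship of A-C1 and the A-C4 oxygen on a ring bearing A-C2/A-C3 methoxy and A-C6 methyl groups. This is the oxygen pattern of coenzyme Q0, whose hydroquinone, benzylated at the open hydroxyl and triflated at the flanked one, serves as electrophile. Hydrogenolysis then unmasks the target.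

Key step: step 8

Remark on the chemistry: the target has no stereocentre and no configurationally stable axis. It is achiral, so no enantiomer has to be selected and no step needs stereocontrol.

Remark on design: the two chelated hydroxyls (B-C2, C-C2) are left free on purpose. B-C4–OH travels as a silyl ether, which is orthogonal to the benzyl groups removed at the end.

Step 1
Reactants: 1 2,3-dimethoxy-5-methyl-1,4-benzoquinone
Product: 2 2,3-dimethoxy-5-methylbenzene-1,4-diol
Conditions: Na2S2O4 (aq), Et2O, rt, Ar
Reagents that add atoms: none
Why: Dithionite reduction of a 1,4-benzoquinone to its hydroquinone is fast in a two-phase system and leaves the methoxy and methyl groups untouched.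

Step 2
Reactants: 2 2,3-dimethoxy-5-methylbenzene-1,4-diol, 3 benzyl bromide
Product: 4 4-(benzyloxy)-2,3-dimethoxy-6-methylphenol
Conditions: BnBr (1.0 equiv), K2CO3 (1.1 equiv), degassed DMF, Ar, 0 °C to rt
Reagents that add atoms: benzyl bromide (3), BrCc1ccccc1
Why: Williamson ether synthesis under substrate control, in which one equivalent of halide and a mild carbonate base should alkylate first the hydroxyl next to the ring hydrogen, since it is slightly more acidic and much more accessible than the one wedged between methyl and methoxy, while exclusion of air prevents re-oxidation.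

Step 3
Reactants: 4 4-(benzyloxy)-2,3-dimethoxy-6-methylphenol
Product: 5 4-(benzyloxy)-2,3-dimethoxy-6-methylphenyl trifluoromethanesulfonate
Conditions: Tf2O (1.2 equiv), pyridine (3 equiv), CH2Cl2, 0 °C to rt
Reagents that add atoms: trifluoromethanesulfonic anhydride, O=S(=O)(OS(=O)(=O)C(F)(F)F)C(F)(F)F
Why: O-Sulfonylation of a phenol with triflic anhydride and pyridine uses an electrophile reactive enough to reach a doubly ortho-flanked hydroxyl, and the benzyl and methyl ethers are inert to it.

Step 4
Reactants: 6 orsellinic acid (2,4-dihydroxy-6-methylbenzoic acid), 3 benzyl bromide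
Product: 7 benzyl orsellinate (benzyl 2,4-dihydroxy-6-methylbenzoate)
Conditions: BnBr (1.05 equiv), KHCO3 (1.2 equiv), DMF, rt
Reagents that add atoms: benzyl bromide (3), BrCc1ccccc1
Why: Carboxylate SN2 alkylation, in which hydrogen carbonate ionises only the carboxylic acid so both phenols stay free, and room temperature avoids decarboxylation.

Step 5
Reactants: 6 orsellinic acid
Product: 9 4-(tert-butyldimethylsilyloxy)-2-hydroxy-6-methylbenzoic acid, via silyl ester 8 (not isolated)
Conditions: TBSCl (2.1 equiv), imidazole (4.5 equiv), DMF, 0 °C to rt; then AcOH/THF/H2O, rt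
Reagents that add atoms: tert-butyldimethylsilyl chloride, CC(C)(C)[Si](C)(C)Cl
Why: Imidazole-promoted silylation takes the carboxyl group and the unchelated 4-OH while the hydrogen-bonded 2-OH lags behind, and dilute acetic acid then hydrolyses the far more labile silyl ester selectively, conditions to which aryl silyl ethers are stable.

Step 6
Reactants: 7 benzyl orsellinate, 9 4-(tert-butyldimethylsilyloxy)-2-hydroxy-6-methylbenzoic acid
Product: 10 benzyl 4-{[4-(tert-butyldimethylsilyloxy)-2-hydroxy-6-methylbenzoyl]oxy}-2-hydroxy-6-methylbenzoate
Conditions: DCC (1.1 equiv), toluene, rt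
Reagents that add atoms: none
Why: Carbodiimide (Steglich-type) esterification as routinely used for depsides, in which the unchelated 4-OH of 7 is the only competent nucleophile and the chelated 2-OH groups of both partners remain spectators.

Step 7
Reactants: 10 benzyl 4-{[4-(tert-butyldimethylsilyloxy)-2-hydroxy-6-methylbenzoyl]oxy}-2-hydroxy-6-methylbenzoate
Product: 11 benzyl lecanorate (benzyl 4-[(2,4-dihydroxy-6-methylbenzoyl)oxy]-2-hydroxy-6-methylbenzoate)
Conditions: TBAF (1.1 equiv), AcOH (1.5 equiv), THF, 0 °C
Reagents that add atoms: none
Why: Fluoride-induced cleavage of an aryl silyl ether, buffered with acetic acid so that the liberated phenoxide is protonated at once and cannot attack the depside or benzyl ester carbonyl.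

Step 8
Reactants: 5 4-(benzyloxy)-2,3-dimethoxy-6-methylphenyl trifluoromethanesulfonate (1.2 equiv), 11 benzyl lecanorate, 12 carbon monoxide
Product: 13 tridepside with benzyl ether at A-C4 and benzyl ester on ring C (benzyl 4-({4-[(4-benzyloxy-2,3-dimethoxy-6-methylbenzoyl)oxy]-2-hydroxy-6-methylbenzoyl}oxy)-2-hydroxy-6-methylbenzoate)
Conditions: Pd(OAc)2 (10 mol %), Xantphos (12 mol %), i-Pr2NEt (2 equiv), CO (1 atm), 4 Å MS, toluene, 95 °C
Reagents that add atoms: carbon monoxide (12), [C-]#[O+]
Why: Pd(0)/Xantphos inserts into the A-C1–OTf bond of 5, CO migrates into the aryl–palladium bond, and the cationic aroylpalladium (triflate does not coordinate) takes up the B-C4 phenoxide of 11 and expels the aryl ester by reductive elimination, so the A-C1–C(=O) bond and the C(=O)–O–B-C4 bond are made in one turnover and the ester is assembled at the metal instead of by attack on a carbonyl walled in by the A-C2 methoxy and A-C6 methyl groups. The closest known reaction type is the palladium-catalysed aryloxycarbonylation (carbonylative esterification) of aryl triflates and halides with phenols, including weakly nucleophilic acidic phenols; this electron-rich, doubly ortho-substituted triflate is a demanding member of that class, which is why CO is held at one atmosphere so as not to starve oxidative addition and 5 is used in slight excess. No ring is closed and no stereocentre is created. The selectivity required is acylation of one phenol out of three: the B-C2 and C-C2 hydroxyls are each tied into a six-membered hydrogen bond with the ortho ester carbonyl and are crowded by it, whereas the B-C4 hydroxyl is unchelated, unhindered and, being para to an ester, the most acidic, so the amine base ionises it alone. A hindered tertiary amine, dry toluene and the absence of any alcohol should keep the existing B–C depside link and the benzyl ester from acyl exchange, and the benzyl ether is inert.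

Step 9
Reactants: 13 tridepside with benzyl ether at A-C4 and benzyl ester on ring C
Product: 14 target tridepside CNP0319613.0 (4-({4-[(4-hydroxy-2,3-dimethoxy-6-methylbenzoyl)oxy]-2-hydroxy-6-methylbenzoyl}oxy)-2-hydroxy-6-methylbenzoic acid)
Conditions: H2 (1 atm), 10% Pd/C, EtOAc, rt
Reagents that add atoms: none
Why: Catalytic hydrogenolysis cleaves the benzylic C–O bonds of the aryl benzyl ether and the benzyl ester in one operation while aryl esters, methyl ethers and phenols are inert, and a non-nucleophilic solvent at room temperature avoids solvolysis of the depside links and decarboxylation of the freed acid.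

Compound list
1 | 2,3-dimethoxy-5-methyl-1,4-benzoquinone | CC1=CC(=O)C(OC)=C(OC)C1=O | starting material
2 | 2,3-dimethoxy-5-methylbenzene-1,4-diol | COc1c(O)cc(C)c(O)c1OC | intermediate
3 | benzyl bromide | BrCc1ccccc1 | starting material
4 | 4-(benzyloxy)-2,3-dimethoxy-6-methylphenol | COc1c(OCc2ccccc2)cc(C)c(O)c1OC | intermediate
5 | 4-(benzyloxy)-2,3-dimethoxy-6-methylphenyl trifluoromethanesulfonate | COc1c(OCc2ccccc2)cc(C)c(OS(=O)(=O)C(F)(F)F)c1OC | intermediate
6 | orsellinic acid | Cc1cc(O)cc(O)c1C(=O)O | starting material
7 | benzyl orsellinate | Cc1cc(O)cc(O)c1C(=O)OCc1ccccc1 | intermediate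
8 | tert-butyldimethylsilyl 4-(tert-butyldimethylsilyloxy)-2-hydroxy-6-methylbenzoate | Cc1cc(O[Si](C)(C)C(C)(C)C)cc(O)c1C(=O)O[Si](C)(C)C(C)(C)C | intermediate
9 | 4-(tert-butyldimethylsilyloxy)-2-hydroxy-6-methylbenzoic acid | Cc1cc(O[Si](C)(C)C(C)(C)C)cc(O)c1C(=O)O | intermediate
10 | benzyl 4-{[4-(tert-butyldimethylsilyloxy)-2-hydroxy-6-methylbenzoyl]oxy}-2-hydroxy-6-methylbenzoate | Cc1cc(O[Si](C)(C)C(C)(C)C)cc(O)c1C(=O)Oc1cc(C)c(C(=O)OCc2ccccc2)c(O)c1 | intermediate
11 | benzyl lecanorate | Cc1cc(O)cc(O)c1C(=O)Oc1cc(C)c(C(=O)OCc2ccccc2)c(O)c1 | intermediate
12 | carbon monoxide | [C-]#[O+] | starting material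
13 | tridepside with A-C4 benzyl ether and ring C benzyl ester | COc1c(OCc2ccccc2)cc(C)c(C(=O)Oc2cc(C)c(C(=O)Oc3cc(C)c(C(=O)OCc4ccccc4)c(O)c3)c(O)c2)c1OC | intermediate
14 | CNP0319613.0 | COc1c(O)cc(C)c(C(=O)Oc2cc(C)c(C(=O)Oc3cc(C)c(C(=O)O)c(O)c3)c(O)c2)c1OC | target

Total step count: 9.
Longest linear sequence: 5 steps (6 → 9 → 10 → 11 → 13 → 14; the branch 1 → 2 → 4 → 5 → 13 → 14 is equally long).

Steps most likely to fail

1. Step 8.
- Risk: oxidative addition of CO-ligated palladium(0) into the electron-rich, doubly ortho-flanked aryl–oxygen bond may be too slow. During prolonged heating the phenoxide could then attack the sulfur of the triflate or exchange acyl groups within the didepside.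
- Fallback: carbonylation and ester formation are separated, so that forcing conditions never meet the fragile didepside.
- Setting out from 5, hydroxycarbonylation (Pd(OAc)2, dppf, CO, Et3N, DMF/H2O, 100 °C) should give 4-(benzyloxy)-2,3-dimethoxy-6-methylbenzoic acid F1.
- This acid and 11 are then condensed with trifluoroacetic anhydride in toluene at room temperature. This acid-side activation has acylium character, which is the established remedy for 2,6-disubstituted benzoic acids in depside chemistry. It again selects the unchelated B-C4 hydroxyl.
- The route is rejoined at 13.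

2. Step 2.
- Risk: discrimination between the two hydroxyls may be incomplete, the second hydroxyl may also be alkylated, and the phenoxide may be re-oxidised by traces of air.
- Fallback: the two oxygens are differentiated by ester cleavage instead of by alkylation.
- Setting out from 2, acetylation (Ac2O, pyridine) should give 2,3-dimethoxy-5-methyl-1,4-phenylene diacetate F2.
- Controlled methanolysis (K2CO3, MeOH, 0 °C, Ar) should remove the acetate next to the ring hydrogen much faster than the one between methyl and methoxy, giving 4-hydroxy-2,3-dimethoxy-6-methylphenyl acetate F3.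
- Benzylation (3, K2CO3, acetone) should give 4-(benzyloxy)-2,3-dimethoxy-6-methylphenyl acetate F4.
- Full methanolysis (K2CO3, MeOH, rt) then returns to the route at 4.

3. Step 5.
- Risk: silylation may spread to the chelated 2-OH, the aryl silyl ether may be lost while the silyl ester is hydrolysed, or the electron-rich free acid may decarboxylate on handling.
- Fallback: the carboxyl group is masked as its benzyl ester during silylation.
- Setting out from 7, TBSCl and imidazole in CH2Cl2 should silylate only the unchelated hydroxyl and give benzyl 4-(tert-butyldimethylsilyloxy)-2-hydroxy-6-methylbenzoate F5.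
- Hydrogenolysis (H2, Pd/C, EtOAc) then frees the acid and comes back to the route at 9.

Further compounds
F1 | step 8 | 4-(benzyloxy)-2,3-dimethoxy-6-methylbenzoic acid | COc1c(OCc2ccccc2)cc(C)c(C(=O)O)c1OC
F2 | step 2 | 2,3-dimethoxy-5-methyl-1,4-phenylene diacetate | COc1c(OC(C)=O)cc(C)c(OC(C)=O)c1OC
F3 | step 2 | 4-hydroxy-2,3-dimethoxy-6-methylphenyl acetate | COc1c(O)cc(C)c(OC(C)=O)c1OC
F4 | step 2 | 4-(benzyloxy)-2,3-dimethoxy-6-methylphenyl acetate | COc1c(OCc2ccccc2)cc(C)c(OC(C)=O)c1OC
F5 | step 5 | benzyl 4-(tert-butyldimethylsilyloxy)-2-hydroxy-6-methylbenzoate | Cc1cc(O[Si](C)(C)C(C)(C)C)cc(O)c1C(=O)OCc1ccccc1
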